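**Plan**
- Numbering: C1 carries the isopropenyl group, ketones sit at C3, C6 and C10, the ether oxygen bridges C5 and methyl-bearing C8, and the ester carbon C19 sits on C12 of the C12=C13 alkene. The three ketones are traced back to carbinols and the ester to a C19–O10 lactone, so the base-labile keto groups appear only in the last step.
- Key cut: C19–C12 and C19–O10, back to CO and a 14-membered cycloalkyne (C12≡C13). This works because C19 is bonded to C12 and C12 is joined to the C10 oxygen through C11 alone, so O10 can hand CO to C12 through a five-membered lactone annulated on the 14-membered carbocycle.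
- Further cuts: C12≡C13 (ring-closing alkyne metathesis), C2–C3 (alkyllithium plus aldehyde), C10–C11 (propargylation), O–C5 (epoxide opening), C6–C7 and C8–C9 (two epoxide openings at the CH2 groups of 2-methylglycidol), C1–C14 (enolate alkylation).
- Forward order: tetrahydrofuran ring (steps 1–5), C9–C12 arm (7–10), union with the C1/C2/C13/C14 fragment (17), 14-membered ring (19), lactone ring (21), lactone opening and triple oxidation (22–23).
- Stereochemistry: C8 from (R)-2-methylglycidol (its C–O bond is never broken); C5 from a Shi epoxidation of an E alkene and invertive 5-endo opening; C1 from an oxazolidinone-directed alkylation; the C12=C13 geometry from syn addition in step 21; the carbinol centres C3, C6 and C10 are erased at the end.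

Key step: step 21

Remark: atom numbers are those of the target macrocycle throughout and TBS is tert-butyldimethylsilyl; the C3 carbinol is formed without control and carried as both epimers (3RS), which converge in step 23.

**Step 1**
Reactants: 1 (R)-(2-methyloxiran-2-yl)methanol
Product: 2 (S)-2-methylpent-4-ene-1,2-diol
Conditions: CH2=CHMgBr (3 equiv), CuI (10 mol%), THF, −30 to 0 °C; aq. NH4Cl
Reagents that add atoms: vinylmagnesium bromide, C=C[Mg]Br
Why: Copper-catalysed Grignard opening of the epoxide (SN2 at the unsubstituted CH2, the future C9) leaves the C8–O bond untouched, so the quaternary centre keeps the configuration of 1; one equivalent of Grignard is spent on the hydroxyl group.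

**Step 2**
Reactants: 2 (S)-2-methylpent-4-ene-1,2-diol
Product: 4 (S)-2-methyl-2-(prop-2-en-1-yl)oxirane, via primary tosylate 3 (not isolated)
Conditions: NaH (2.2 equiv), 1-(p-tolylsulfonyl)imidazole, THF, 0 °C to rt; the volatile epoxide is kept as a dried solution
Reagents that add atoms: none
Why: One-pot epoxide formation from a 1,2-diol: the primary alkoxide is sulfonylated selectively and the tertiary alkoxide then displaces the tosylate (intramolecular Williamson reaction), so the C8–O bond and its configuration are kept.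

**Step 3**
Reactants: 4 (S)-2-methyl-2-(prop-2-en-1-yl)oxirane; 5 tert-butyl(but-3-yn-1-yloxy)dimethylsilane
Product: 7 (S)-9-(TBS-oxy)-4-methylnon-1-en-6-yn-4-ol, via lithium acetylide 6 (not isolated)
Conditions: 5, n-BuLi, THF, −78 °C; BF3·OEt2; then 4, −78 °C
Reagents that add atoms: none
Why: Yamaguchi–Hirao alkynylation: the BF3-activated epoxide is opened by the lithium acetylide at its CH2 carbon (SN2), forming C6–C7 and freeing the tertiary C8 hydroxyl without touching the stereocentre.

**Step 4**
Reactants: 7 (S)-9-(TBS-oxy)-4-methylnon-1-en-6-yn-4-ol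
Product: 8 (4S,6E)-9-(TBS-oxy)-4-methylnona-1,6-dien-4-ol
Conditions: Na, NH3(l)/THF, −78 to −33 °C; NH4Cl
Reagents that add atoms: none
Why: Dissolving-metal (Birch-type) reduction of the dialkylalkyne proceeds through the trans-vinyl anion and gives the E alkene C5=C6, while the isolated terminal alkene, the alkoxide and the silyl ether are inert.

**Step 5**
Reactants: 8 (4S,6E)-9-(TBS-oxy)-4-methylnona-1,6-dien-4-ol
Product: 10 (2S,3R,5S)-2-[2-(TBS-oxy)ethyl]-5-methyl-5-(prop-2-en-1-yl)oxolan-3-ol (5S,6R,8S in target numbering), via (5R,6R)-epoxide 9 (not isolated)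
Conditions: D-fructose-derived Shi ketone (30 mol%), KHSO5 (Oxone), K2CO3, Bu4NHSO4, MeCN/CH2(OMe)2/aq. Na2B4O7 buffer, 0 °C; extraction; then camphorsulfonic acid (10 mol%), CH2Cl2, 0 °C to rt
Reagents that add atoms: potassium peroxymonosulfate, [K+].[O-]S(=O)(=O)OO
Why: Shi asymmetric epoxidation: the chiral dioxirane should epoxidise the trans-disubstituted C5=C6 bond (the monosubstituted allyl alkene reacts far more slowly) to the (5R,6R)-epoxide through the spiro transition state, and acid then lets the tertiary C8–OH open it at C5 with inversion (5-endo-tet, the 4-exo alternative being strained), which sets C5 as S and places the C6 hydroxyl trans to the C5 side chain.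

**Step 6**
Reactants: 10 tetrahydrofuranol (5S,6R,8S)
Product: 11 6-O-TBS ether of 10 (5S,6R,8S)
Conditions: TBSOTf, 2,6-lutidine, CH2Cl2, −78 to 0 °C
Reagents that add atoms: tert-butyldimethylsilyl trifluoromethanesulfonate, CC(C)(C)[Si](C)(C)OS(=O)(=O)C(F)(F)F
Why: Silyl ether formation masks the C6 hydroxyl before the allyl group is cleaved, which prevents lactol formation with the future C10 aldehyde that lies on the same ring face.

**Step 7**
Reactants: 11 bis-silyl ether with allyl group (5S,6R,8S)
Product: 13 C10 aldehyde (5S,6R,8R), via ozonide 12 (not isolated)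
Conditions: O3, CH2Cl2, −78 °C; then PPh3, −78 °C to rt
Reagents that add atoms: ozone, [O-][O+]=O
Why: Ozonolysis of the only C=C bond with reductive work-up (Criegee mechanism) turns the allyl group into the C9–C10 aldehyde without affecting any stereocentre.

**Step 8**
Reactants: 13 C10 aldehyde (5S,6R,8R)
Product: 14 homopropargylic alcohol with terminal alkyne (5S,6R,8S,10R)
Conditions: allenylboronic acid pinacol ester (1.5 equiv), (R)-TRIP phosphoric acid (10 mol%), 4 Å molecular sieves, toluene, −20 °C; aq. NaHCO3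
Reagents that add atoms: allenylboronic acid pinacol ester, C=C=CB1OC(C)(C)C(C)(C)O1
Why: Chiral phosphoric acid-catalysed propargylation: the allenylboronate adds through a closed six-membered SE2′ transition state, so only the homopropargylic (not the allenic) carbinol forms and C10–C11 is made; the catalyst is expected to favour the 10R epimer drawn, a centre that is oxidised at the end.

**Step 9**
Reactants: 14 homopropargylic alcohol (5S,6R,8S,10R)
Product: 15 tris-silyl ether with terminal alkyne (5S,6R,8S,10R)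
Conditions: TBSOTf, 2,6-lutidine, CH2Cl2, −78 to 0 °C
Reagents that add atoms: tert-butyldimethylsilyl trifluoromethanesulfonate, CC(C)(C)[Si](C)(C)OS(=O)(=O)C(F)(F)F
Why: Silyl ether formation protects the C10 carbinol for the organolithium steps that follow.

**Step 10**
Reactants: 15 tris-silyl ether with terminal alkyne
Product: 17 tris-silyl ether with methyl-capped alkyne (5S,6R,8S,10R), via lithium acetylide 16 (not isolated)
Conditions: n-BuLi, THF, −78 °C; MeI, −78 °C to rt
Reagents that add atoms: iodomethane, CI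
Why: Deprotonation of the terminal alkyne and SN2 methylation of the acetylide installs the methyl cap needed for alkyne metathesis.

**Step 11**
Reactants: 17 tris-silyl ether with methyl-capped alkyne
Product: 18 primary C3 alcohol with 6,10-bis-TBS ethers (5S,6R,8S,10R)
Conditions: HF·pyridine, pyridine, THF, 0 °C
Reagents that add atoms: none
Why: Fluoride-mediated desilylation is faster at the unhindered primary silyl ether than at the two secondary ones, so only O3 is freed (selective deprotection).

**Step 12**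
Reactants: 18 primary C3 alcohol
Product: 19 C3 aldehyde (5S,6R,8S,10R)
Conditions: Dess–Martin periodinane, NaHCO3, CH2Cl2, 0 °C to rt
Reagents that add atoms: none
Why: Dess–Martin oxidation gives the aldehyde under buffered, non-basic conditions that neither epimerise C5 nor eliminate the β-alkoxy group.

**Step 13**
Reactants: 20 (R)-4-benzyloxazolidin-2-one; 21 3-methylbut-2-enoyl chloride
Product: 23 (R)-4-benzyl-3-(3-methylbut-2-enoyl)oxazolidin-2-one, via N-lithio oxazolidinone 22 (not isolated)
Conditions: n-BuLi, THF, −78 °C; then 21, −78 to 0 °C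
Reagents that add atoms: none
Why: N-Acylation of the lithiated oxazolidinone with the acid chloride is the standard entry to Evans imides.

**Step 14**
Reactants: 23 (R)-4-benzyl-3-(3-methylbut-2-enoyl)oxazolidin-2-one; 24 1-bromobut-2-yne
Product: 26 (R)-4-benzyl-3-[(2R)-2-(prop-1-en-2-yl)hex-4-ynoyl]oxazolidin-2-one, via sodium dienolate 25 (not isolated)
Conditions: NaN(SiMe3)2, THF, −78 °C; then 24, −78 to −45 °C
Reagents that add atoms: none
Why: Evans deconjugative alkylation: γ-deprotonation gives the chelated (Z)-dienolate, which the propargylic bromide alkylates at the α-carbon (future C1) on the face opposite the benzyl group, forming C1–C14 and setting C1 (R in 26–28, the same spatial arrangement being S once C2 carries the C3 oxygen).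

**Step 15**
Reactants: 26 alkylated imide
Product: 27 (R)-2-(prop-1-en-2-yl)hex-4-yn-1-ol
Conditions: LiBH4, MeOH (1 equiv), Et2O, 0 °C
Reagents that add atoms: none
Why: Reductive removal of the auxiliary (hydride attack at the exocyclic imide carbonyl) gives the primary C2 alcohol without epimerising C1 and returns the oxazolidinone.

**Step 16**
Reactants: 27 (R)-2-(prop-1-en-2-yl)hex-4-yn-1-ol
Product: 28 (R)-5-(iodomethyl)-6-methylhept-6-en-2-yne
Conditions: I2, PPh3, imidazole, CH2Cl2, 0 °C
Reagents that add atoms: iodine, II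
Why: Appel-type iodination converts the primary alcohol into the iodide by SN2 at C2, away from the stereocentre.

**Step 17**
Reactants: 28 (R)-5-(iodomethyl)-6-methylhept-6-en-2-yne; 19 C3 aldehyde
Product: 30 C3 carbinol, acyclic diyne (1S,3RS,5S,6R,8S,10R), via alkyllithium 29 (not isolated)
Conditions: 28, t-BuLi (2.1 equiv), Et2O/pentane, −78 °C; then 19, −78 °C; H2O
Reagents that add atoms: none
Why: Iodine–lithium exchange gives the primary alkyllithium, whose 1,2-addition to the aldehyde forms C2–C3; the new C3 carbinol is not controlled and both epimers are carried on because C3 becomes a ketone in step 23.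

**Step 18**
Reactants: 30 C3 carbinol
Product: 31 3,6,10-tris-TBS ether, acyclic diyne (1S,3RS,5S,6R,8S,10R)
Conditions: TBSOTf, 2,6-lutidine, CH2Cl2, −78 to 0 °C
Reagents that add atoms: tert-butyldimethylsilyl trifluoromethanesulfonate, CC(C)(C)[Si](C)(C)OS(=O)(=O)C(F)(F)F
Why: Silyl ether formation removes the last free hydroxyl before the alkylidyne catalyst is used.

**Step 19**
Reactants: 31 tris-TBS diyne
Product: 32 14-membered cycloalkyne tris-TBS ether (1S,3RS,5S,6R,8S,10R)
Conditions: Mo(≡C-C6H4-4-OMe)(OSiPh3)3 (10 mol%), 5 Å molecular sieves, toluene (2 mM), 80 °C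
Reagents that add atoms: none
Why: Ring-closing alkyne metathesis: the molybdenum alkylidyne exchanges the two methyl-capped alkynes through metallacyclobutadienes, but-2-yne is trapped by the sieves, and the C12≡C13 bond closes the 14-membered ring at high dilution, with alkenes, ethers and silyl ethers tolerated.

**Step 20**
Reactants: 32 cycloalkyne tris-TBS ether
Product: 33 14-membered cycloalkyne-3,6,10-triol (1S,3RS,5S,6R,8S,10R)
Conditions: Bu4NF (6 equiv), THF, rt to 45 °C
Reagents that add atoms: none
Why: Fluoride cleaves the three secondary silyl ethers (global desilylation), and no base-sensitive group is present at this stage.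

**Step 21**
Reactants: 33 14-membered cycloalkyne-3,6,10-triol
Product: 34 macrocycle-fused (E)-α-alkylidene γ-butyrolactone 3,6-diol (1S,3RS,5S,6R,8R,10R)
Conditions: PdCl2 (10 mol%), PPh3 (20 mol%), SnCl2 (10 mol%), CO (8 atm), MeCN, 75 °C
Reagents that add atoms: carbon monoxide, [C-]#[O+]
Why: Under CO the divalent palladium chloride/tin dichloride/phosphine catalyst converts the C10 hydroxyl into an alkoxycarbonyl–palladium species, the ring alkyne inserts syn into its Pd–C bond (forming C19–C12 with palladium on C13), and protonolysis of the alkenyl–palladium by the HCl released in the first event puts H on C13 cis to C19 and returns PdCl2. The closest known reaction type is the palladium-catalysed cyclocarbonylation of homopropargylic alcohols to α-methylene and (E)-α-alkylidene γ-butyrolactones, applied here to an alkyne that lies inside a 14-membered ring. The lactone ring (O10, C10, C11, C12, C19) closes in the 5-exo-dig mode and is annulated across C10–C12 of the macrocycle; no stereocentre is created, and the only new stereoelement, the C12=C13 geometry with C14 trans to C19, is fixed by the syn addition. The step needs regioselectivity (C19 to C12, not C13) and chemoselectivity among three hydroxyls, and both come from the tether, since only O10 is homopropargylic whereas O3 and O6 could reach the alkyne only through rings of seven or more atoms. Free carbinols rather than silyl ethers are used at C3 and C6 because the medium generates HCl.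

**Step 22**
Reactants: 34 lactone diol
Product: 36 methyl ester 3,6,10-triol (1S,3RS,5S,6R,8S,10R,12E), via lithium carboxylate 35 (not isolated)
Conditions: LiOH (1.1 equiv), THF/H2O, 0 °C to rt; evaporate to dryness; MeI, DMF, 0 °C to rt; pH 7 work-up
Reagents that add atoms: lithium hydroxide, [Li+].[OH-]; iodomethane, CI
Why: Saponification of the lactone (acyl–oxygen cleavage) is followed by SN2 O-methylation of the carboxylate without any acidification, so the γ-hydroxy acid cannot re-lactonise, and no ketone is present to suffer from the base.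

**Step 23**
Reactants: 36 methyl ester 3,6,10-triol
Product: 37 target, methyl (1S,5S,8S,12E)-5,8-epoxy-1-isopropenyl-8-methyl-3,6,10-trioxocyclotetradec-12-ene-12-carboxylate
Conditions: Dess–Martin periodinane (5 equiv), NaHCO3, CH2Cl2, 0 °C to rt
Reagents that add atoms: none
Why: Dess–Martin oxidation of the three secondary carbinols under buffered conditions unveils the C3, C6 and C10 ketones at the very end, so the epimerisable C5–H, the β-alkoxy ketones and the isomerisation-prone 2-alkylidene-4-oxo ester never meet base.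

**Compound list**
1 | (R)-(2-methyloxiran-2-yl)methanol | C[C@@]1(CO)CO1 | starting material
2 | (S)-2-methylpent-4-ene-1,2-diol | C[C@@](O)(CO)CC=C | intermediate
3 | (S)-2-hydroxy-2-methylpent-4-en-1-yl 4-methylbenzenesulfonate | C[C@@](O)(COS(=O)(=O)c1ccc(C)cc1)CC=C | intermediate (not isolated)
4 | (S)-2-methyl-2-(prop-2-en-1-yl)oxirane | C[C@]1(CC=C)CO1 | intermediate
5 | tert-butyl(but-3-yn-1-yloxy)dimethylsilane | C#CCCO[Si](C)(C)C(C)(C)C | starting material
6 | [4-(TBS-oxy)but-1-yn-1-yl]lithium | [Li]C#CCCO[Si](C)(C)C(C)(C)C | intermediate (not isolated)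
7 | (S)-9-(TBS-oxy)-4-methylnon-1-en-6-yn-4-ol | C[C@@](O)(CC#CCCO[Si](C)(C)C(C)(C)C)CC=C | intermediate
8 | (4S,6E)-9-(TBS-oxy)-4-methylnona-1,6-dien-4-ol | C[C@@](O)(C/C=C/CCO[Si](C)(C)C(C)(C)C)CC=C | intermediate
9 | (2S)-1-{(2R,3R)-3-[2-(TBS-oxy)ethyl]oxiran-2-yl}-2-methylpent-4-en-2-ol | C[C@@](O)(C[C@H]1O[C@@H]1CCO[Si](C)(C)C(C)(C)C)CC=C | intermediate (not isolated)
10 | (2S,3R,5S)-2-[2-(TBS-oxy)ethyl]-5-methyl-5-(prop-2-en-1-yl)oxolan-3-ol | C=CC[C@@]1(C)C[C@@H](O)[C@H](CCO[Si](C)(C)C(C)(C)C)O1 | intermediate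
11 | 3-O-TBS ether of 10 (5S,6R,8S in target numbering) | C=CC[C@@]1(C)C[C@@H](O[Si](C)(C)C(C)(C)C)[C@H](CCO[Si](C)(C)C(C)(C)C)O1 | intermediate
12 | 1,2,4-trioxolane (ozonide) of 11, both epimers at the trioxolane carbon | C1(C[C@@]2(C)C[C@@H](O[Si](C)(C)C(C)(C)C)[C@H](CCO[Si](C)(C)C(C)(C)C)O2)OCOO1 | intermediate (not isolated)
13 | 2-[(2R,4R,5S)-4-(TBS-oxy)-5-[2-(TBS-oxy)ethyl]-2-methyloxolan-2-yl]acetaldehyde | O=CC[C@@]1(C)C[C@@H](O[Si](C)(C)C(C)(C)C)[C@H](CCO[Si](C)(C)C(C)(C)C)O1 | intermediate
14 | (2R)-1-[(2S,4R,5S)-4-(TBS-oxy)-5-[2-(TBS-oxy)ethyl]-2-methyloxolan-2-yl]pent-4-yn-2-ol | C#CC[C@@H](O)C[C@@]1(C)C[C@@H](O[Si](C)(C)C(C)(C)C)[C@H](CCO[Si](C)(C)C(C)(C)C)O1 | intermediate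
15 | O10-TBS ether of 14 (5S,6R,8S,10R) | C#CC[C@@H](O[Si](C)(C)C(C)(C)C)C[C@@]1(C)C[C@@H](O[Si](C)(C)C(C)(C)C)[C@H](CCO[Si](C)(C)C(C)(C)C)O1 | intermediate
16 | lithium acetylide of 15 | [Li]C#CC[C@@H](O[Si](C)(C)C(C)(C)C)C[C@@]1(C)C[C@@H](O[Si](C)(C)C(C)(C)C)[C@H](CCO[Si](C)(C)C(C)(C)C)O1 | intermediate (not isolated)
17 | methyl-capped alkyne tris-TBS ether (5S,6R,8S,10R) | CC#CC[C@@H](O[Si](C)(C)C(C)(C)C)C[C@@]1(C)C[C@@H](O[Si](C)(C)C(C)(C)C)[C@H](CCO[Si](C)(C)C(C)(C)C)O1 | intermediate
18 | 2-[(2S,3R,5S)-3-(TBS-oxy)-5-[(2R)-2-(TBS-oxy)hex-4-yn-1-yl]-5-methyloxolan-2-yl]ethan-1-ol | CC#CC[C@@H](O[Si](C)(C)C(C)(C)C)C[C@@]1(C)C[C@@H](O[Si](C)(C)C(C)(C)C)[C@H](CCO)O1 | intermediate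
19 | 2-[(2S,3R,5S)-3-(TBS-oxy)-5-[(2R)-2-(TBS-oxy)hex-4-yn-1-yl]-5-methyloxolan-2-yl]acetaldehyde | CC#CC[C@@H](O[Si](C)(C)C(C)(C)C)C[C@@]1(C)C[C@@H](O[Si](C)(C)C(C)(C)C)[C@H](CC=O)O1 | intermediate
20 | (R)-4-benzyloxazolidin-2-one | O=C1N[C@H](Cc2ccccc2)CO1 | starting material
21 | 3-methylbut-2-enoyl chloride | CC(C)=CC(=O)Cl | starting material
22 | N-lithio-(R)-4-benzyloxazolidin-2-one | [Li]N1[C@H](Cc2ccccc2)COC1=O | intermediate (not isolated)
23 | (R)-4-benzyl-3-(3-methylbut-2-enoyl)oxazolidin-2-one | CC(C)=CC(=O)N1[C@H](Cc2ccccc2)COC1=O | intermediate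
24 | 1-bromobut-2-yne | CC#CCBr | starting material
25 | sodium (Z)-dienolate of 23 | C=C(C)/C=C(\[O-])N1[C@H](Cc2ccccc2)COC1=O.[Na+] | intermediate (not isolated)
26 | (R)-4-benzyl-3-[(2R)-2-(prop-1-en-2-yl)hex-4-ynoyl]oxazolidin-2-one | C=C(C)[C@@H](CC#CC)C(=O)N1[C@H](Cc2ccccc2)COC1=O | intermediate
27 | (R)-2-(prop-1-en-2-yl)hex-4-yn-1-ol | C=C(C)[C@H](CO)CC#CC | intermediate
28 | (R)-5-(iodomethyl)-6-methylhept-6-en-2-yne | C=C(C)[C@H](CI)CC#CC | intermediate
29 | [(2R)-2-(prop-1-en-2-yl)hex-4-yn-1-yl]lithium | C=C(C)[C@H](C[Li])CC#CC | intermediate (not isolated)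
30 | acyclic diyne C3 carbinol, 6,10-bis-TBS ether (1S,3RS,5S,6R,8S,10R), both C3 epimers | CC#CC[C@@H](O[Si](C)(C)C(C)(C)C)C[C@@]1(C)C[C@@H](O[Si](C)(C)C(C)(C)C)[C@H](CC(O)C[C@H](CC#CC)C(C)=C)O1 | intermediate
31 | acyclic diyne 3,6,10-tris-TBS ether (1S,3RS,5S,6R,8S,10R) | CC#CC[C@@H](O[Si](C)(C)C(C)(C)C)C[C@@]1(C)C[C@@H](O[Si](C)(C)C(C)(C)C)[C@H](CC(O[Si](C)(C)C(C)(C)C)C[C@H](CC#CC)C(C)=C)O1 | intermediate
32 | (1S,3RS,5S,6R,8S,10R)-3,6,10-tris(TBS-oxy)-5,8-epoxy-1-isopropenyl-8-methylcyclotetradec-12-yne | C=C(C)[C@H]1CC#CC[C@@H](O[Si](C)(C)C(C)(C)C)C[C@@]2(C)C[C@@H](O[Si](C)(C)C(C)(C)C)[C@H](CC(O[Si](C)(C)C(C)(C)C)C1)O2 | intermediate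
33 | (1S,3RS,5S,6R,8S,10R)-5,8-epoxy-1-isopropenyl-8-methylcyclotetradec-12-yne-3,6,10-triol | C=C(C)[C@H]1CC#CC[C@@H](O)C[C@@]2(C)C[C@@H](O)[C@H](CC(O)C1)O2 | intermediate (key-step precursor)
34 | (1S,3RS,5S,6R,8R,10R,12E)-lactone: O10–C19(=O)–C12 γ-butyrolactone with exocyclic C12=C13, 3,6-diol | C=C(C)[C@H]1C/C=C3\C[C@H](C[C@@]2(C)C[C@@H](O)[C@H](CC(O)C1)O2)OC3=O | intermediate (key-step product)
35 | lithium (1S,3RS,5S,6R,8S,10R,12E)-5,8-epoxy-3,6,10-trihydroxy-1-isopropenyl-8-methylcyclotetradec-12-ene-12-carboxylate | C=C(C)[C@H]1C/C=C(/C(=O)[O-])C[C@@H](O)C[C@@]2(C)C[C@@H](O)[C@H](CC(O)C1)O2.[Li+] | intermediate (not isolated)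
36 | methyl (1S,3RS,5S,6R,8S,10R,12E)-5,8-epoxy-3,6,10-trihydroxy-1-isopropenyl-8-methylcyclotetradec-12-ene-12-carboxylate | C=C(C)[C@H]1C/C=C(/C(=O)OC)C[C@@H](O)C[C@@]2(C)C[C@@H](O)[C@H](CC(O)C1)O2 | intermediate
37 | methyl (1S,5S,8S,12E)-5,8-epoxy-1-isopropenyl-8-methyl-3,6,10-trioxocyclotetradec-12-ene-12-carboxylate | C=C(C)[C@H]1C/C=C(/C(=O)OC)CC(=O)C[C@@]2(C)CC(=O)[C@H](CC(=O)C1)O2 | target

**Step count and risks**
Total: 23 steps. Longest linear sequence: 19 steps (steps 1–12, then 17–23) from 1; the side branch is steps 13–16.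

The three steps most likely to fail:

Step 21 (cyclocarbonylation). What may go wrong: sluggish insertion of the ring alkyne into the alkoxycarbonyl–palladium bond, competing 5-endo hydroalkoxylation of the alkyne by O10, or addition of the HCl formed in the medium to the isopropenyl group. The fallback sets out from triol 33 and delivers the carbonyl in separate events. Silylation with (Me2SiH)2NH gives the tris(dimethylsilyl) ether F1. Pt2(dvtms)3 (zerovalent platinum) then brings about intramolecular syn hydrosilylation from O10 (5-exo-dig) to the cyclic alkenylsiloxane F2, with silicon on C12 and hydrogen on C13. Iododesilylation with N-iodosuccinimide (retention), followed by K2CO3/MeOH to strip the remaining silicon, gives the 12-iodoalkene triol F3. Carbonylative lactonisation (PdCl2(PPh3)2, CO 1 atm, Et3N, DMF) then closes the same lactone with retention of geometry and comes back to the route at 34.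

Step 22 (lactone opening and methylation). What may go wrong: re-closure of the γ-hydroxy ester to the five-membered lactone during methylation or work-up, so that 36 cannot be carried into the oxidation. The fallback sets out from lactone 34 and never passes through a γ-hydroxy ester. (i-Bu)2AlH reduces the lactone to the tetraol F4 (C19 as a primary allylic alcohol). Dess–Martin periodinane oxidises all four carbinols to the triketo enal F5. NaClO2/NaH2PO4/2-methylbut-2-ene (Pinnick oxidation) gives the triketo acid F6, and Me3SiCHN2 in MeOH/toluene methylates it, so the sequence comes back to the route at 37.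

Step 17 (fragment union). What may go wrong: enolisation of the β-alkoxy aldehyde by the basic alkyllithium, with possible β-elimination that opens the tetrahydrofuran, or Wurtz-type coupling during the iodine–lithium exchange. The fallback sets out from aldehyde 19 and reverses the polarity (Corey–Seebach). Propane-1,3-dithiol with MgBr2·OEt2 gives the 1,3-dithiane F7. Lithiation (t-BuLi, THF/HMPA, −78 °C) and alkylation with iodide 28 give the 2,2-dialkyl dithiane F8. MeI/CaCO3 in aqueous MeCN unmasks the C3 ketone F9, and NaBH4 reduces it to the carbinol epimers, so the sequence comes back to the route at 30.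

**Further compounds**
F1 | step 21 | tris(dimethylsilyl) ether of triol 33 | C=C(C)[C@H]1CC#CC[C@@H](O[SiH](C)C)C[C@@]2(C)C[C@@H](O[SiH](C)C)[C@H](CC(O[SiH](C)C)C1)O2
F2 | step 21 | cyclic alkenylsiloxane (O10–SiMe2–C12, H on C13), 3,6-bis(dimethylsilyl) ether | C=C(C)[C@H]1C/C=C3\C[C@H](C[C@@]2(C)C[C@@H](O[SiH](C)C)[C@H](CC(O[SiH](C)C)C1)O2)O[Si]3(C)C
F3 | step 21 | 12-iodo-cyclotetradec-12-ene-3,6,10-triol (iodine trans to C14) | C=C(C)[C@H]1C/C=C(/I)C[C@@H](O)C[C@@]2(C)C[C@@H](O)[C@H](CC(O)C1)O2
F4 | step 22 | 12-(hydroxymethyl)-cyclotetradec-12-ene-3,6,10-triol (tetraol) | C=C(C)[C@H]1C/C=C(/CO)C[C@@H](O)C[C@@]2(C)C[C@@H](O)[C@H](CC(O)C1)O2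
F5 | step 22 | 3,6,10-trioxo-cyclotetradec-12-ene-12-carbaldehyde | C=C(C)[C@H]1C/C=C(/C=O)CC(=O)C[C@@]2(C)CC(=O)[C@H](CC(=O)C1)O2
F6 | step 22 | 3,6,10-trioxo-cyclotetradec-12-ene-12-carboxylic acid | C=C(C)[C@H]1C/C=C(/C(=O)O)CC(=O)C[C@@]2(C)CC(=O)[C@H](CC(=O)C1)O2
F7 | step 17 | 1,3-dithiane of aldehyde 19 | CC#CC[C@@H](O[Si](C)(C)C(C)(C)C)C[C@@]1(C)C[C@@H](O[Si](C)(C)C(C)(C)C)[C@H](CC2SCCCS2)O1
F8 | step 17 | 2,2-dialkyl-1,3-dithiane (C3 masked, C2–C3 bond formed) | CC#CC[C@@H](O[Si](C)(C)C(C)(C)C)C[C@@]1(C)C[C@@H](O[Si](C)(C)C(C)(C)C)[C@H](CC2(C[C@H](CC#CC)C(C)=C)SCCCS2)O1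
F9 | step 17 | acyclic diyne C3 ketone, 6,10-bis-TBS ether | CC#CC[C@@H](O[Si](C)(C)C(C)(C)C)C[C@@]1(C)C[C@@H](O[Si](C)(C)C(C)(C)C)[C@H](CC(=O)C[C@H](CC#CC)C(C)=C)O1
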